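Ring A = C1–C5/C10 and ring B = C5–C10 (halimane numbering). Ring A hides a Claisen retron: the quaternary C4 is bonded to C5, which is allylic to C1=C10. Ring A is therefore closed last by ring contraction of a 2-alkenyl-3,4-dihydro-2H-pyran-5-carboxylate, in which an oxygen links C1 to the carbon that becomes the C4 methyl. One [3,3] shift forms C4–C5, the C1=C10 alkene and both ring A stereocentres (C5 by transfer from the C1–O carbinol, C4 by the enforced boat). The precursor is ring B, built by asymmetric conjugate addition to 2-methylcyclohexenone, joined to a cyclic vinylogous carbonate; the released formyl group is finally reduced to CH3.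

Key step: step 9

Remark on numbering: C4 = quaternary carbon with CO2Me and CH3, C5 = ring-fusion CH, C10 = ring-fusion alkene carbon, C1 = alkene CH, C8 and C9 = methyl-bearing carbons of ring B, C11–C15 = side chain. The β face carries H5, the C4 ester and the C9 side chain; the α face carries the C4, C8 and C9 methyl groups.

Assumption: the ligand enantiomers in steps 1 and 7 are those that give the configurations drawn; compounds 1, 4 and 8 are commercial.

Step 1
Reactants: 1 2-methylcyclohex-2-en-1-one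
Product: 3 [(3R)-2,3-dimethylcyclohex-1-en-1-yl]oxy(trimethyl)silane, via aluminium enolate 2 (not isolated)
Conditions: Me3Al, copper thiophene-2-carboxylate (CuO2CC4H3S, 2 mol %), chiral BINOL-derived phosphoramidite (4 mol %), Et2O, −30 °C; then Me3SiOTf, −30 °C → rt
Reagents that add atoms: trimethylaluminium C[Al](C)C; trimethylsilyl trifluoromethanesulfonate C[Si](C)(C)OS(=O)(=O)C(F)(F)F
Why: Copper-catalysed asymmetric conjugate addition of the methyl group (ligand-controlled face of the enone) sets C8 as R, and the regiodefined aluminium enolate 2 is trapped on oxygen as the C9=C10 silyl enol ether.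

Step 2
Reactants: 3 [(3R)-2,3-dimethylcyclohex-1-en-1-yl]oxy(trimethyl)silane; 4 but-3-en-2-one
Product: 5 (2S,3R)-2,3-dimethyl-2-(3-oxobutyl)cyclohexan-1-one
Conditions: BF3·OEt2, i-PrOH, CH2Cl2, −78 °C
Reagents that add atoms: none
Why: Mukaiyama–Michael addition to the BF3-activated enone creates the C9 quaternary centre, the electrophile entering anti to the pseudoaxial C8 methyl group so that the new chain is trans to C8–CH3 and the two methyl groups are cis (9S).

Step 3
Reactants: 5 (2S,3R)-2,3-dimethyl-2-(3-oxobutyl)cyclohexan-1-one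
Product: 6 methyl (2E)-5-[(1S,2R)-1,2-dimethyl-6-oxocyclohexyl]-3-methylpent-2-enoate
Conditions: (MeO)2P(O)CH2CO2Me, NaH, THF, 0 → 40 °C; chromatographic removal of the minor Z isomer
Reagents that add atoms: trimethyl phosphonoacetate COC(=O)CP(=O)(OC)OC
Why: Horner–Wadsworth–Emmons olefination attacks only the unhindered methyl ketone (the ring ketone is flanked by the quaternary C9) and should give mainly the thermodynamically favoured E enoate.

Step 4
Reactants: 6 methyl (2E)-5-[(1S,2R)-1,2-dimethyl-6-oxocyclohexyl]-3-methylpent-2-enoate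
Product: 7 methyl (2E)-5-[(1S,6R)-1,6-dimethyl-2-(trifluoromethanesulfonyloxy)cyclohex-2-en-1-yl]-3-methylpent-2-enoate
Conditions: Tf2O, 2,6-di-tert-butyl-4-methylpyridine, CH2Cl2, 0 °C → rt
Reagents that add atoms: trifluoromethanesulfonic anhydride O=S(=O)(OS(=O)(=O)C(F)(F)F)C(F)(F)F
Why: Enol triflate formation under non-basic conditions: the ring ketone can enolise only towards C5, so a single C10=C5 vinyl triflate results and the enoate stays untouched.

Step 5
Reactants: 8 methyl 5,5-dimethoxypentanoate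
Product: 10 methyl (2E)-5,5-dimethoxy-2-(methoxymethylidene)pentanoate, via sodium formyl-ester enolate 9 (not isolated)
Conditions: NaH, HCO2Me, cat. MeOH, THF, 0 °C → rt; then Me2SO4, DMF, rt
Reagents that add atoms: methyl formate COC=O; dimethyl sulfate COS(=O)(=O)OC
Why: Crossed Claisen condensation of the ester enolate with methyl formate gives the stabilised enolate 9, whose O-methylation by the hard electrophile dimethyl sulfate gives the E β-methoxyacrylate.

Step 6
Reactants: 10 methyl (2E)-5,5-dimethoxy-2-(methoxymethylidene)pentanoate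
Product: 11 methyl (2E)-2-(methoxymethylidene)-5-oxopentanoate
Conditions: sulfonic acid resin (Amberlyst-15), acetone/H2O, rt
Reagents that add atoms: water O
Why: Acid-catalysed acetal hydrolysis frees the aldehyde, the push–pull enol ether being too weakly basic to hydrolyse under these mild conditions.

Step 7
Reactants: 7 methyl (2E)-5-[(1S,6R)-1,6-dimethyl-2-(trifluoromethanesulfonyloxy)cyclohex-2-en-1-yl]-3-methylpent-2-enoate; 11 methyl (2E)-2-(methoxymethylidene)-5-oxopentanoate
Product: 12 methyl (2E)-5-[(1S,6R)-2-[(1S,4E)-1-hydroxy-5-methoxy-4-(methoxycarbonyl)pent-4-en-1-yl]-1,6-dimethylcyclohex-2-en-1-yl]-3-methylpent-2-enoate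
Conditions: CrCl2 (4 equiv), NiCl2 (5 mol %), chiral 2-(2-sulfonamidoaryl)oxazoline ligand, Et3N, THF, rt; aqueous work-up
Reagents that add atoms: none
Why: Nozaki–Hiyama–Kishi coupling: zerovalent nickel inserts into the vinyl triflate, transmetallation gives a vinyl species of trivalent chromium that adds only to the aldehyde, and the chiral sulfonamide ligand on chromium selects the aldehyde face that gives the (1S) carbinol at C1.

Step 8
Reactants: 12 methyl (2E)-5-[(1S,6R)-2-[(1S,4E)-1-hydroxy-5-methoxy-4-(methoxycarbonyl)pent-4-en-1-yl]-1,6-dimethylcyclohex-2-en-1-yl]-3-methylpent-2-enoate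
Product: 13 methyl (2S)-2-[(5R,6S)-6-[(3E)-5-methoxy-3-methyl-5-oxopent-3-en-1-yl]-5,6-dimethylcyclohex-1-en-1-yl]-3,4-dihydro-2H-pyran-5-carboxylate
Conditions: pyridinium p-toluenesulfonate (10 mol %), toluene, 90 °C, 5 Å molecular sieves
Reagents that add atoms: none
Why: Acid-catalysed intramolecular trans-etherification of the β-methoxyacrylate (addition–elimination at the β-carbon, 6-endo-trig, loss of methanol) closes the six-membered cyclic vinylogous carbonate, which is also the thermodynamically preferred isomer over the lactone (as in the acyl-lactone rearrangement), without touching C1.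

Step 9
Reactants: 13 methyl (2S)-2-[(5R,6S)-6-[(3E)-5-methoxy-3-methyl-5-oxopent-3-en-1-yl]-5,6-dimethylcyclohex-1-en-1-yl]-3,4-dihydro-2H-pyran-5-carboxylate
Product: 14 methyl (1S,5S,6R,8aS)-1-formyl-5-[(3E)-5-methoxy-3-methyl-5-oxopent-3-en-1-yl]-5,6-dimethyl-1,2,3,5,6,7,8,8a-octahydronaphthalene-1-carboxylate
Conditions: degassed 1,2-dichlorobenzene (0.02 M), 2,6-di-tert-butyl-4-methylphenol (5 mol %), base-washed sealed tube, 210 °C
Reagents that add atoms: none
Why: Mechanism: concerted thermal [3,3]-sigmatropic (Claisen) shift of the allyl vinyl ether C5=C10–C1–O–CH=C4 contained in 13, breaking C1–O and forming C4–C5, the C1=C10 alkene and the C4 formyl group. The closest known reaction types are the ring contraction of 2-alkenyl-3,4-dihydro-2H-pyrans to cyclohex-3-enecarbaldehydes and the classical rearrangement of allyl ethers of formylacetates (allyl vinylogous carbonates). Ring A closes by C4–C5 bond formation in a six-to-six ring contraction whose two-carbon C2–C3 tether forces a bicyclo[2.2.2]octane-like boat transition state. C5 is set by suprafacial chirality transfer from the (S)-C1 carbinol: with C2 in the alkene plane cis to C5, the C1–O bond lies on the α face of the ring B alkene, so C4 arrives there and H5 ends up β. C4 is set by the boat together with the fixed geometries of both π systems (C6 trans to C1 on the ring B alkene, C3 cis to O on the enol ether), which place the new formyl group cis to C6 and the methoxycarbonyl group cis to H5. The step needs periselectivity for the [3,3] shift over retro-hetero-Diels–Alder cleavage or ionisation of the allylic C1–O bond, which the neutral non-polar medium and the preorganised intramolecular array should secure, while C8 and C9 are spectators.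

Step 10
Reactants: 14 methyl (1S,5S,6R,8aS)-1-formyl-5-[(3E)-5-methoxy-3-methyl-5-oxopent-3-en-1-yl]-5,6-dimethyl-1,2,3,5,6,7,8,8a-octahydronaphthalene-1-carboxylate
Product: 16 methyl (1S,5S,6R,8aS)-5-[(3E)-5-methoxy-3-methyl-5-oxopent-3-en-1-yl]-1,5,6-trimethyl-1,2,3,5,6,7,8,8a-octahydronaphthalene-1-carboxylate, via tosylhydrazone 15 (not isolated)
Conditions: TsNHNH2, EtOH, 40 °C; then catecholborane, CHCl3, 0 °C; NaOAc·3H2O, 60 °C
Reagents that add atoms: none
Why: Tosylhydrazone formation followed by hydride reduction with catecholborane and loss of sulfinate and N2 from the resulting diazene (reductive deoxygenation of a carbonyl group through its tosylhydrazone) turns the formyl group into the C4 methyl, the quaternary C4 being unable to epimerise.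

Step 11
Reactants: 16 methyl (1S,5S,6R,8aS)-5-[(3E)-5-methoxy-3-methyl-5-oxopent-3-en-1-yl]-1,5,6-trimethyl-1,2,3,5,6,7,8,8a-octahydronaphthalene-1-carboxylate
Product: 17 methyl (1S,5S,6R,8aS)-5-[(3E)-5-hydroxy-3-methylpent-3-en-1-yl]-1,5,6-trimethyl-1,2,3,5,6,7,8,8a-octahydronaphthalene-1-carboxylate
Conditions: i-Bu2AlH (2.2 equiv), CH2Cl2, −78 °C; aq. potassium sodium tartrate
Reagents that add atoms: none
Why: 1,2-Reduction of the conjugated, unhindered ester by DIBAL-H at low temperature, the C4 ester being shielded by its quaternary α-carbon and the ring fusion.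

Step 12
Reactants: 17 methyl (1S,5S,6R,8aS)-5-[(3E)-5-hydroxy-3-methylpent-3-en-1-yl]-1,5,6-trimethyl-1,2,3,5,6,7,8,8a-octahydronaphthalene-1-carboxylate
Product: 18 methyl (1S,5S,6R,8aS)-5-[(3E)-5-acetoxy-3-methylpent-3-en-1-yl]-1,5,6-trimethyl-1,2,3,5,6,7,8,8a-octahydronaphthalene-1-carboxylate (target)
Conditions: Ac2O, pyridine, cat. DMAP, CH2Cl2, 0 °C → rt
Reagents that add atoms: acetic anhydride CC(=O)OC(C)=O
Why: Nucleophile-catalysed O-acetylation of the primary allylic alcohol.

Compound list
1 | 2-methylcyclohex-2-en-1-one | CC1=CCCCC1=O | starting material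
2 | dimethylaluminium (3R)-2,3-dimethylcyclohex-1-en-1-olate | C[C@@H]1CCCC(O[Al](C)C)=C1C | intermediate
3 | [(3R)-2,3-dimethylcyclohex-1-en-1-yl]oxy(trimethyl)silane | C[C@@H]1CCCC(O[Si](C)(C)C)=C1C | intermediate
4 | but-3-en-2-one | CC(=O)C=C | starting material
5 | (2S,3R)-2,3-dimethyl-2-(3-oxobutyl)cyclohexan-1-one | O=C1CCC[C@@H](C)[C@]1(C)CCC(C)=O | intermediate
6 | methyl (2E)-5-[(1S,2R)-1,2-dimethyl-6-oxocyclohexyl]-3-methylpent-2-enoate | O=C1CCC[C@@H](C)[C@]1(C)CC/C(C)=C/C(=O)OC | intermediate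
7 | methyl (2E)-5-[(1S,6R)-1,6-dimethyl-2-(trifluoromethanesulfonyloxy)cyclohex-2-en-1-yl]-3-methylpent-2-enoate | O=S(=O)(OC1=CCC[C@@H](C)[C@]1(C)CC/C(C)=C/C(=O)OC)C(F)(F)F | intermediate
8 | methyl 5,5-dimethoxypentanoate | COC(=O)CCCC(OC)OC | starting material
9 | sodium enolate of methyl 2-formyl-5,5-dimethoxypentanoate | [Na+].[O-]C=C(CCC(OC)OC)C(=O)OC | intermediate
10 | methyl (2E)-5,5-dimethoxy-2-(methoxymethylidene)pentanoate | CO/C=C(\CCC(OC)OC)C(=O)OC | intermediate
11 | methyl (2E)-2-(methoxymethylidene)-5-oxopentanoate | CO/C=C(\CCC=O)C(=O)OC | intermediate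
12 | methyl (2E)-5-[(1S,6R)-2-[(1S,4E)-1-hydroxy-5-methoxy-4-(methoxycarbonyl)pent-4-en-1-yl]-1,6-dimethylcyclohex-2-en-1-yl]-3-methylpent-2-enoate | CO/C=C(\CC[C@H](O)C1=CCC[C@@H](C)[C@]1(C)CC/C(C)=C/C(=O)OC)C(=O)OC | intermediate
13 | methyl (2S)-2-[(5R,6S)-6-[(3E)-5-methoxy-3-methyl-5-oxopent-3-en-1-yl]-5,6-dimethylcyclohex-1-en-1-yl]-3,4-dihydro-2H-pyran-5-carboxylate | COC(=O)C1=CO[C@@H](CC1)C2=CCC[C@@H](C)[C@]2(C)CC/C(C)=C/C(=O)OC | intermediate
14 | methyl (1S,5S,6R,8aS)-1-formyl-5-[(3E)-5-methoxy-3-methyl-5-oxopent-3-en-1-yl]-5,6-dimethyl-1,2,3,5,6,7,8,8a-octahydronaphthalene-1-carboxylate | COC(=O)[C@@]1(C=O)CCC=C2[C@@H]1CC[C@@H](C)[C@]2(C)CC/C(C)=C/C(=O)OC | intermediate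
15 | N-tosylhydrazone of aldehyde 14 | COC(=O)[C@@]1(C=NNS(=O)(=O)c3ccc(C)cc3)CCC=C2[C@@H]1CC[C@@H](C)[C@]2(C)CC/C(C)=C/C(=O)OC | intermediate
16 | methyl (1S,5S,6R,8aS)-5-[(3E)-5-methoxy-3-methyl-5-oxopent-3-en-1-yl]-1,5,6-trimethyl-1,2,3,5,6,7,8,8a-octahydronaphthalene-1-carboxylate | COC(=O)[C@@]1(C)CCC=C2[C@@H]1CC[C@@H](C)[C@]2(C)CC/C(C)=C/C(=O)OC | intermediate
17 | methyl (1S,5S,6R,8aS)-5-[(3E)-5-hydroxy-3-methylpent-3-en-1-yl]-1,5,6-trimethyl-1,2,3,5,6,7,8,8a-octahydronaphthalene-1-carboxylate | COC(=O)[C@@]1(C)CCC=C2[C@@H]1CC[C@@H](C)[C@]2(C)CC/C(C)=C/CO | intermediate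
18 | methyl (1S,5S,6R,8aS)-5-[(3E)-5-acetoxy-3-methylpent-3-en-1-yl]-1,5,6-trimethyl-1,2,3,5,6,7,8,8a-octahydronaphthalene-1-carboxylate | COC(=O)[C@@]1(C)CCC=C2[C@@H]1CC[C@@H](C)[C@]2(C)CC/C(C)=C/COC(C)=O | target

Total step count: 12. Longest linear sequence: 10 steps (steps 1–4 and 7–12; steps 5 and 6 make the side fragment).

Steps most likely to fail

Step 9 (key step). The boat transition state of a push–pull enol ether may demand a temperature at which retro-hetero-Diels–Alder cleavage or heterolysis of the allylic C1–O bond competes, which would erase the stereochemical relay. The fallback runs the same bond construction as a lactone enolate rearrangement at lower temperature; it sets out from 7 and comes back at 14.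
- Triflate 7 is coupled under the conditions of step 7 with dimethyl 2-(3-oxopropyl)propanedioate F1 (made from dimethyl malonate and acrolein with catalytic NaOMe) to give the (S)-hydroxy malonate F2.
- F2 lactonises (camphorsulfonic acid, toluene, 80 °C) to the α-methoxycarbonyl δ-lactone F3.
- Me3SiOTf/Et3N convert F3 into the silyl ketene acetal F4, which on heating in toluene (110–140 °C) should undergo the Ireland–Claisen ring contraction through the same boat to the trimethylsilyl ester F5.
- Hydrolytic work-up gives the half-acid F6, whose new carboxyl group stands where the formyl group of 14 stands.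
- Oxalyl chloride with catalytic DMF gives the acid chloride F7, and LiAlH(O-t-Bu)3 (THF, −78 °C) reduces it to aldehyde 14.

Step 7. Facial selectivity at the aldehyde may be poor because the chiral chromium complex has to override the bias of the hindered, chiral vinyl partner. The fallback sets the carbinol by reagent-controlled ketone reduction instead; it sets out from 7 and 11 and comes back at 12.
- Ligand-free coupling (CrCl2, cat. NiCl2, DMF) gives 12 together with its C1 epimer F8.
- The mixture is oxidised with 1,1,1-triacetoxy-1,1-dihydro-1,2-benziodoxol-3(1H)-one to the single enone F9.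
- Corey–Bakshi–Shibata reduction with catecholborane and the (R)-configured 2-methyl oxazaborolidine catalyst (cyclohexenyl as the large group, CH2 as the small group) should return the (S)-alcohol 12.

Step 10. The non-enolisable α-formyl ester may lose its formyl group by retro-Claisen-type C–C cleavage during hydrazone formation, or hydride addition to the neopentyl hydrazone may stall. The fallback removes the oxygen through the alcohol; it sets out from 14 and comes back at 16.
- NaBH4 (MeOH, −20 °C) reduces the formyl group to the neopentyl alcohol F10.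
- I2/PPh3/imidazole (toluene, 80 °C, Appel-type) gives the iodide F11.
- Bu3SnH/AIBN (benzene, 80 °C) removes the iodine to give 16.

Further compounds
F1 | step 9 | dimethyl 2-(3-oxopropyl)propanedioate | O=CCCC(C(=O)OC)C(=O)OC
F2 | step 9 | dimethyl 2-[(3S)-3-hydroxy-3-[(5R,6S)-6-[(3E)-5-methoxy-3-methyl-5-oxopent-3-en-1-yl]-5,6-dimethylcyclohex-1-en-1-yl]propyl]propanedioate | COC(=O)C(CC[C@H](O)C1=CCC[C@@H](C)[C@]1(C)CC/C(C)=C/C(=O)OC)C(=O)OC
F3 | step 9 | methyl (6S)-6-[(5R,6S)-6-[(3E)-5-methoxy-3-methyl-5-oxopent-3-en-1-yl]-5,6-dimethylcyclohex-1-en-1-yl]-2-oxooxane-3-carboxylate | COC(=O)C1CC[C@H](OC1=O)C2=CCC[C@@H](C)[C@]2(C)CC/C(C)=C/C(=O)OC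
F4 | step 9 | methyl (2S)-2-[(5R,6S)-6-[(3E)-5-methoxy-3-methyl-5-oxopent-3-en-1-yl]-5,6-dimethylcyclohex-1-en-1-yl]-6-(trimethylsilyloxy)-3,4-dihydro-2H-pyran-5-carboxylate | COC(=O)C1=C(O[Si](C)(C)C)O[C@@H](CC1)C2=CCC[C@@H](C)[C@]2(C)CC/C(C)=C/C(=O)OC
F5 | step 9 | trimethylsilyl ester of acid F6 | COC(=O)[C@@]1(C(=O)O[Si](C)(C)C)CCC=C2[C@@H]1CC[C@@H](C)[C@]2(C)CC/C(C)=C/C(=O)OC
F6 | step 9 | (1S,5S,6R,8aS)-1-(methoxycarbonyl)-5-[(3E)-5-methoxy-3-methyl-5-oxopent-3-en-1-yl]-5,6-dimethyl-1,2,3,5,6,7,8,8a-octahydronaphthalene-1-carboxylic acid | COC(=O)[C@@]1(C(=O)O)CCC=C2[C@@H]1CC[C@@H](C)[C@]2(C)CC/C(C)=C/C(=O)OC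
F7 | step 9 | acid chloride of acid F6 | COC(=O)[C@@]1(C(Cl)=O)CCC=C2[C@@H]1CC[C@@H](C)[C@]2(C)CC/C(C)=C/C(=O)OC
F8 | step 7 | methyl (2E)-5-[(1S,6R)-2-[(1R,4E)-1-hydroxy-5-methoxy-4-(methoxycarbonyl)pent-4-en-1-yl]-1,6-dimethylcyclohex-2-en-1-yl]-3-methylpent-2-enoate | CO/C=C(\CC[C@@H](O)C1=CCC[C@@H](C)[C@]1(C)CC/C(C)=C/C(=O)OC)C(=O)OC
F9 | step 7 | methyl (2E)-5-[(1S,6R)-2-[(4E)-5-methoxy-4-(methoxycarbonyl)pent-4-enoyl]-1,6-dimethylcyclohex-2-en-1-yl]-3-methylpent-2-enoate | CO/C=C(\CCC(=O)C1=CCC[C@@H](C)[C@]1(C)CC/C(C)=C/C(=O)OC)C(=O)OC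
F10 | step 10 | methyl (1S,5S,6R,8aS)-1-(hydroxymethyl)-5-[(3E)-5-methoxy-3-methyl-5-oxopent-3-en-1-yl]-5,6-dimethyl-1,2,3,5,6,7,8,8a-octahydronaphthalene-1-carboxylate | COC(=O)[C@@]1(CO)CCC=C2[C@@H]1CC[C@@H](C)[C@]2(C)CC/C(C)=C/C(=O)OC
F11 | step 10 | methyl (1R,5S,6R,8aS)-1-(iodomethyl)-5-[(3E)-5-methoxy-3-methyl-5-oxopent-3-en-1-yl]-5,6-dimethyl-1,2,3,5,6,7,8,8a-octahydronaphthalene-1-carboxylate | COC(=O)[C@@]1(CI)CCC=C2[C@@H]1CC[C@@H](C)[C@]2(C)CC/C(C)=C/C(=O)OC
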